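**Retrosynthetic overview**
- Target 14 comes from 13 by cleaving the two MOM ethers in the last step.
- The strategy rests on the ketone carbon. It is bonded to C1' of the fully substituted ring A and to Cα of a plain Cα=Cβ–phenyl (ring B) styryl unit, so both of its C–C bonds can be cut at once to give aryl iodide 10, carbon monoxide 11 and styrene 12 (three-component carbonylative Heck coupling).
- Iodide 10 comes from iodination of the last ring A C–H of ester 9, and 9 from Steglich esterification of phenol 7 with (S)-2-methylbutanoic acid 8, which supplies the only stereocentre.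
- Phenol 7 comes from directed ortho-lithiation, borylation and oxidation of the symmetric bis-MOM ether 4, itself made by methylation, double copper-catalysed hydroxylation and MOM protection of 2,6-dibromo-4-methoxyphenol 1.
- No ring is constructed: ring A and ring B are bought as benzene rings, and ring A is decorated substituent by substituent before the key coupling.

Key step: step 7

Remark: chalcone numbering is used (ring A carries the carbonyl at C1'). Acid 8 is assumed to be of high enantiomeric purity, since it is the only source of the stereocentre.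

**Route**

Step 1
Reactants: 1 2,6-dibromo-4-methoxyphenol
Product: 2 1,3-dibromo-2,5-dimethoxybenzene
Conditions: MeI, K2CO3, acetone, reflux
Reagents that add atoms: iodomethane, CI
Why: Williamson ether synthesis, in which the acidic 2,6-dibromophenol is deprotonated by K2CO3 and the phenoxide is O-methylated by MeI in an SN2 reaction.

Step 2
Reactants: 2 1,3-dibromo-2,5-dimethoxybenzene
Product: 3 2,5-dimethoxybenzene-1,3-diol
Conditions: Cu(acac)2 (5 mol%), N,N'-bis(4-hydroxy-2,6-dimethylphenyl)oxalamide (5 mol%), LiOH·H2O, DMSO/H2O (4:1), 100 °C, Ar; then aq. HCl to pH 3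
Reagents that add atoms: lithium hydroxide, [Li+].[OH-]
Why: Ullmann-type copper-catalysed hydroxylation of aryl bromides with hydroxide under oxalamide ligand acceleration should replace both equivalent C–Br bonds, each of which has only one ortho substituent, by C–OH.

Step 3
Reactants: 3 2,5-dimethoxybenzene-1,3-diol
Product: 4 2,5-dimethoxy-1,3-bis(methoxymethoxy)benzene
Conditions: NaH, MOMCl, THF/DMF, 0 °C → rt
Reagents that add atoms: chloromethyl methyl ether, COCCl
Why: Williamson-type O-alkylation of the bis-phenoxide with the hard electrophile MOMCl should give the bis-acetal, which protects both hydroxyls and provides the directing groups for the next step.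

Step 4
Reactants: 4 2,5-dimethoxy-1,3-bis(methoxymethoxy)benzene
Product: 7 3,6-dimethoxy-2,4-bis(methoxymethoxy)phenol, via aryllithium 5 (not isolated), via dimethyl arylboronate 6 (not isolated)
Conditions: n-BuLi, TMEDA, THF, −78 → 0 °C; B(OMe)3, −78 °C → rt; 30% H2O2, AcOH, 0 °C → rt
Reagents that add atoms: hydrogen peroxide, OO (the phenolic oxygen of 7); n-butyllithium, [Li]CCCC (lithium of 5 only); trimethyl borate, COB(OC)OC (B(OMe)2 group of 6 only)
Why: Directed ortho-metalation, in which the OMOM and OMe groups flanking either of the two equivalent ring C–H positions cooperate, gives aryllithium 5, which is trapped as boronate 6 and converted into the phenol by peroxide-induced aryl migration from boron to oxygen (boronate oxidation).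

Step 5
Reactants: 7 3,6-dimethoxy-2,4-bis(methoxymethoxy)phenol; 8 (S)-2-methylbutanoic acid
Product: 9 3,6-dimethoxy-2,4-bis(methoxymethoxy)phenyl (S)-2-methylbutanoate
Conditions: DCC, DMAP (cat.), CH2Cl2, 0 °C → rt
Reagents that add atoms: none
Why: Steglich esterification (carbodiimide activation with DMAP acyl transfer) should acylate the hindered phenol under near-neutral conditions in which the α-stereocentre of the acid, which has no activating α-substituent, is carried over unchanged as S.

Step 6
Reactants: 9 3,6-dimethoxy-2,4-bis(methoxymethoxy)phenyl (S)-2-methylbutanoate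
Product: 10 5-iodo-3,6-dimethoxy-2,4-bis(methoxymethoxy)phenyl (S)-2-methylbutanoate
Conditions: NIS (1.1 equiv), TFA (10 mol%), MeCN, 0 °C → rt, dark
Reagents that add atoms: N-iodosuccinimide, O=C1CCC(=O)N1I
Why: Electrophilic aromatic iodination (SEAr) can only occur at the single remaining ring C–H, which is activated by an ortho OMe, an ortho OMOM and a para OMOM group, and catalytic TFA in dry MeCN activates NIS without hydrolysing the acetals.

Step 7
Reactants: 10 5-iodo-3,6-dimethoxy-2,4-bis(methoxymethoxy)phenyl (S)-2-methylbutanoate; 11 carbon monoxide; 12 styrene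
Product: 13 5-[(E)-cinnamoyl]-3,6-dimethoxy-2,4-bis(methoxymethoxy)phenyl (S)-2-methylbutanoate
Conditions: Pd(OAc)2 (5 mol%), (1-Ad)2P(n-Bu) (15 mol%), CO (10 bar), styrene (3 equiv), Et3N (2 equiv), 1,4-dioxane, 100 °C, autoclave
Reagents that add atoms: none
Why: Zerovalent palladium, formed in situ from Pd(OAc)2 and the bulky electron-rich phosphine, adds oxidatively to the C–I bond of 10, CO inserts to give an aroylpalladium iodide, styrene inserts into the acyl–Pd bond with the acyl group going to the unsubstituted terminus and Pd to the benzylic carbon, and syn β-hydride elimination releases the enone while Et3N takes up HI and returns zerovalent palladium. The closest known reaction type is the carbonylative Heck reaction (carbonylative vinylation) of aryl iodides with styrenes, which gives chalcones directly. The step forms the C1'–C(=O) and C(=O)–Cα bonds, closes no ring and creates no stereocentre; its only stereochemical element, the E double bond, follows from syn insertion and syn β-hydride elimination through the less strained rotamer and is the conjugated, more stable isomer. The selectivity needed is carbonylative over direct Heck coupling and linear over branched acylation: the arylpalladium species is flanked by OMe and OMOM, which slows direct alkene insertion and makes CO insertion under 10 bar the faster path, while the electronic bias of styrene places the acyl group on the CH2 terminus. Because both phenols are masked as MOM ethers, no OH is available to intercept the aroylpalladium intermediate, and the weakly basic amine in aprotic dioxane should leave the aryl ester and its α-stereocentre untouched.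

Step 8
Reactants: 13 5-[(E)-cinnamoyl]-3,6-dimethoxy-2,4-bis(methoxymethoxy)phenyl (S)-2-methylbutanoate
Product: 14 5-[(E)-cinnamoyl]-2,4-dihydroxy-3,6-dimethoxyphenyl (S)-2-methylbutanoate (CNP0237988.1)
Conditions: TFA/CH2Cl2 (1:4), H2O (5 equiv), 0 °C; pH 7 phosphate buffer work-up
Reagents that add atoms: none
Why: Acid-catalysed acetal hydrolysis should remove both aryl MOM ethers in a cold, non-nucleophilic medium in which the aryl ester is neither transesterified nor enolised, so the S centre and the E-enone are retained.

**Compound list**
1 | 2,6-dibromo-4-methoxyphenol | COc1cc(Br)c(O)c(Br)c1 | starting material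
2 | 1,3-dibromo-2,5-dimethoxybenzene | COc1cc(Br)c(OC)c(Br)c1 | intermediate
3 | 2,5-dimethoxybenzene-1,3-diol | COc1cc(O)c(OC)c(O)c1 | intermediate
4 | 2,5-dimethoxy-1,3-bis(methoxymethoxy)benzene | COCOc1cc(OC)cc(OCOC)c1OC | intermediate
5 | [3,6-dimethoxy-2,4-bis(methoxymethoxy)phenyl]lithium | [Li]c1c(OC)cc(OCOC)c(OC)c1OCOC | intermediate
6 | dimethyl [3,6-dimethoxy-2,4-bis(methoxymethoxy)phenyl]boronate | COB(OC)c1c(OC)cc(OCOC)c(OC)c1OCOC | intermediate
7 | 3,6-dimethoxy-2,4-bis(methoxymethoxy)phenol | Oc1c(OC)cc(OCOC)c(OC)c1OCOC | intermediate
8 | (S)-2-methylbutanoic acid | CC[C@H](C)C(=O)O | starting material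
9 | 3,6-dimethoxy-2,4-bis(methoxymethoxy)phenyl (S)-2-methylbutanoate | CC[C@H](C)C(=O)Oc1c(OCOC)c(OC)c(OCOC)cc1OC | intermediate
10 | 5-iodo-3,6-dimethoxy-2,4-bis(methoxymethoxy)phenyl (S)-2-methylbutanoate | CC[C@H](C)C(=O)Oc1c(OCOC)c(OC)c(OCOC)c(I)c1OC | intermediate
11 | carbon monoxide | [C-]#[O+] | starting material
12 | styrene | C=Cc1ccccc1 | starting material
13 | 5-[(E)-cinnamoyl]-3,6-dimethoxy-2,4-bis(methoxymethoxy)phenyl (S)-2-methylbutanoate | CC[C@H](C)C(=O)Oc1c(OCOC)c(OC)c(OCOC)c(C(=O)/C=C/c2ccccc2)c1OC | intermediate
14 | 5-[(E)-cinnamoyl]-2,4-dihydroxy-3,6-dimethoxyphenyl (S)-2-methylbutanoate (CNP0237988.1) | CC[C@H](C)C(=O)Oc1c(O)c(OC)c(O)c(C(=O)/C=C/c2ccccc2)c1OC | target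

**Step count**
Total steps: 8. Longest linear sequence: 8 steps (1 → 14).

**Steps most likely to fail**

1. Step 7 (key step). Styrene insertion into the crowded aroylpalladium species may be slow. The intermediate could then be diverted by hydrolysis or reduction, or the non-carbonylative Heck pathway could compete, and prolonged heating with amine could also begin to erode the ester. The fallback builds the enone by carbanion chemistry instead; it sets out from phenol 7 and comes back to the route at 13. Phenol 7 would be silylated (TBSCl, imidazole, DMF) to tert-butyl[3,6-dimethoxy-2,4-bis(methoxymethoxy)phenoxy]dimethylsilane F1. Directed ortho-lithiation of its last ring C–H (n-BuLi, TMEDA, THF, −78 → −20 °C) should give [3-(tert-butyldimethylsilyloxy)-2,5-dimethoxy-4,6-bis(methoxymethoxy)phenyl]lithium F2. This adds in a 1,2 sense to (E)-cinnamaldehyde to give, after NH4Cl quench, racemic (E)-1-[3-(tert-butyldimethylsilyloxy)-2,5-dimethoxy-4,6-bis(methoxymethoxy)phenyl]-3-phenylprop-2-en-1-ol F3. Oxidation of this doubly activated alcohol with MnO2 in CH2Cl2 should give (E)-1-[3-(tert-butyldimethylsilyloxy)-2,5-dimethoxy-4,6-bis(methoxymethoxy)phenyl]-3-phenylprop-2-en-1-one F4. TBAF buffered with AcOH in THF at 0 °C would free (E)-1-[3-hydroxy-2,5-dimethoxy-4,6-bis(methoxymethoxy)phenyl]-3-phenylprop-2-en-1-one F5, and Steglich esterification of F5 with acid 8 (DCC, DMAP, CH2Cl2) gives 13.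

2. Step 8. While the acetals are being cleaved, the liberated 2'-hydroxyl may add to the enone (closure to a flavanone). The ester may also shift to the neighbouring 4'-oxygen or be lost on prolonged exposure to acid or during work-up. The fallback replaces protic hydrolysis by a low-temperature acetal exchange; it sets out from 13 and comes back at 14. Treatment of 13 with Me2BBr in CH2Cl2 at −78 °C should convert both MOM ethers into the bromomethyl ethers, giving 5-[(E)-cinnamoyl]-2,4-bis(bromomethoxy)-3,6-dimethoxyphenyl (S)-2-methylbutanoate F6. This is not isolated but hydrolysed in the cold with THF/aq. NaHCO3 to 14, so the free phenols never meet strong acid.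

3. Step 6. Iodination at the crowded last position may be slow, and the acid built up during a long reaction may strip a MOM group, after which over-iodination or oxidation of the freed phenol could follow. The fallback installs iodine by lithiation before the ester is present; it sets out from phenol 7 and comes back at 10. Phenol 7 is converted as above into the silyl ether F1 and lithiated to F2, which is quenched with I2 in THF at −78 °C to give tert-butyl[5-iodo-3,6-dimethoxy-2,4-bis(methoxymethoxy)phenoxy]dimethylsilane F7. TBAF buffered with AcOH would then give 5-iodo-3,6-dimethoxy-2,4-bis(methoxymethoxy)phenol F8, and Steglich esterification of F8 with acid 8 (DCC, DMAP, CH2Cl2) gives 10.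

**Further compounds**
F1 | step 7 | tert-butyl[3,6-dimethoxy-2,4-bis(methoxymethoxy)phenoxy]dimethylsilane | CC(C)(C)[Si](C)(C)Oc1c(OC)cc(OCOC)c(OC)c1OCOC
F2 | step 7 | [3-(tert-butyldimethylsilyloxy)-2,5-dimethoxy-4,6-bis(methoxymethoxy)phenyl]lithium | [Li]c1c(OC)c(O[Si](C)(C)C(C)(C)C)c(OCOC)c(OC)c1OCOC
F3 | step 7 | (E)-1-[3-(tert-butyldimethylsilyloxy)-2,5-dimethoxy-4,6-bis(methoxymethoxy)phenyl]-3-phenylprop-2-en-1-ol (racemic) | CC(C)(C)[Si](C)(C)Oc1c(OCOC)c(OC)c(OCOC)c(C(O)/C=C/c2ccccc2)c1OC
F4 | step 7 | (E)-1-[3-(tert-butyldimethylsilyloxy)-2,5-dimethoxy-4,6-bis(methoxymethoxy)phenyl]-3-phenylprop-2-en-1-one | CC(C)(C)[Si](C)(C)Oc1c(OCOC)c(OC)c(OCOC)c(C(=O)/C=C/c2ccccc2)c1OC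
F5 | step 7 | (E)-1-[3-hydroxy-2,5-dimethoxy-4,6-bis(methoxymethoxy)phenyl]-3-phenylprop-2-en-1-one | Oc1c(OCOC)c(OC)c(OCOC)c(C(=O)/C=C/c2ccccc2)c1OC
F6 | step 8 | 5-[(E)-cinnamoyl]-2,4-bis(bromomethoxy)-3,6-dimethoxyphenyl (S)-2-methylbutanoate | CC[C@H](C)C(=O)Oc1c(OCBr)c(OC)c(OCBr)c(C(=O)/C=C/c2ccccc2)c1OC
F7 | step 6 | tert-butyl[5-iodo-3,6-dimethoxy-2,4-bis(methoxymethoxy)phenoxy]dimethylsilane | CC(C)(C)[Si](C)(C)Oc1c(OCOC)c(OC)c(OCOC)c(I)c1OC
F8 | step 6 | 5-iodo-3,6-dimethoxy-2,4-bis(methoxymethoxy)phenol | Oc1c(OCOC)c(OC)c(OCOC)c(I)c1OC
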